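**Retrosynthetic overview**
1. The route rests on the carbocycle of the central coumarin (unit B). Its C8 carries C8 of the 7-hydroxycoumarin unit C and lies between the oxygenated carbons C7 and C8a, so it is a 2-aryl-resorcinol whose biaryl bond has four ortho oxygen substituents.
2. After a final O-dealkylation, the pyranone of unit B (C3=C4 and O1–C2) is cut by a Perkin-type condensation into a salicylaldehyde and (coumarin-7-yloxy)acetic acid. The acid supplies unit A and the C3–O–C7 ether.
3. The salicylaldehyde goes back by ortho-formylation to a 2-aryl-3-ethoxyphenol. Its whole benzene ring is taken apart by a cyclobutenone/ynol ether benzannulation into cyclobutenone and 8-(ethoxyethynyl)-7-methoxycoumarin.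
4. The ynol ether comes from umbelliferone by C8 iodination, O-methylation and Sonogashira coupling with ethoxyacetylene. Cyclobutenone comes from 3-oxocyclobutanecarboxylic acid.
5. Ring order: units A and C enter intact as umbelliferone, then the benzene ring of unit B (step 6), and last the pyranone ring of unit B (step 10).

Key step: step 6

Assumption: the target string carries no descriptor for the C8(B)–C8(C) biaryl axis, so the axis is formed without control and every biaryl from 13 onward is taken as the racemate.

**Route**

Step 1
Reactants: 1 umbelliferone (7-hydroxycoumarin)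
Product: 2 7-hydroxy-8-iodocoumarin
Conditions: I2, KI, aq NH3, 0 °C to rt; then dilute H2SO4
Reagents that add atoms: iodine, II
Why: Electrophilic aromatic iodination of the phenoxide, which should take place at C8, the ortho carbon flanked by both ring oxygens and the established site of iodination of this phenol in ammoniacal medium.

Step 2
Reactants: 2 7-hydroxy-8-iodocoumarin
Product: 3 8-iodo-7-methoxycoumarin
Conditions: MeI, K2CO3, acetone, reflux
Reagents that add atoms: iodomethane, CI
Why: Williamson ether synthesis on an acidic phenol, which also removes the free OH that would otherwise cyclise onto the alkyne introduced in the next step.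

Step 3
Reactants: 3 8-iodo-7-methoxycoumarin; 4 ethoxyacetylene (solution in hexanes)
Product: 5 8-(ethoxyethynyl)-7-methoxycoumarin
Conditions: PdCl2(PPh3)2 (cat.), CuI (cat.), Et3N, THF, rt to 40 °C; filtration through Et3N-deactivated silica
Reagents that add atoms: none
Why: Sonogashira coupling, in which the aryl iodide adds to zerovalent palladium near room temperature, so that the acid- and heat-sensitive ynol ether is made and handled under mild basic conditions.

Step 4
Reactants: 6 3-oxocyclobutanecarboxylic acid
Product: 7 3-bromocyclobutanone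
Conditions: HgO, Br2, MgSO4, CH2Cl2, reflux
Reagents that add atoms: bromine, BrBr
Why: Cristol–Firth variant of the Hunsdiecker bromodecarboxylation, in which the acyl hypobromite loses CO2 by a radical chain and the remote ketone is untouched.

Step 5
Reactants: 7 3-bromocyclobutanone
Product: 8 cyclobut-2-en-1-one
Conditions: n-Bu3N (neat), rt, reduced pressure, distillation into a −78 °C trap; kept cold as a toluene solution
Reagents that add atoms: none
Why: E1cB dehydrobromination of a beta-bromo ketone, with the volatile enone distilled away from the non-volatile amine and its salt as it forms so that polymerisation is limited.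

Step 6
Reactants: 5 8-(ethoxyethynyl)-7-methoxycoumarin; 8 cyclobut-2-en-1-one
Product: 13 8-(2-ethoxy-6-hydroxyphenyl)-7-methoxycoumarin, via vinylketene 9 (not isolated), via 4-vinylcyclobutenone 10 (not isolated), via dienylketene 11 (not isolated), via cyclohexadienone 12 (not isolated)
Conditions: toluene, BHT (cat.), sealed vessel, 80 °C (8 added in two portions) until 5 is consumed, then 130 °C
Reagents that add atoms: none
Why: Danheiser benzannulation, the known reaction of cyclobutenones with 1-alkoxyalkynes that gives resorcinol monoethers: at 80 °C 8 opens in a reversible four-electron electrocyclic reaction to vinylketene 9, and the aryl-bearing alkyne carbon of 5 (beta to oxygen, hence nucleophilic) attacks the ketene carbonyl carbon in a [2+2] cycloaddition to give 4-vinylcyclobutenone 10, which creates the C8–C8a and C7–C6 bonds of unit B. At the higher temperature 10 opens to dienylketene 11, and the benzene ring of unit B closes by a thermal disrotatory six-electron electrocyclisation that joins the ketene carbon (future C8a) to the terminal vinyl CH2 (future C4a); cyclohexadienone 12 then tautomerises irreversibly to phenol 13. No lasting stereocentre is made: C4 of 10 is racemic and vanishes on ring opening, and the biaryl axis forms without control. The regiochemistry needed, aryl between OH and OEt, is fixed by the polarity of the ynol ether, and it delivers the two oxygens already differentiated (free OH for the later lactone O1, OEt as the masked C7 hydroxyl). Chemoselectivity for the alkyne over the coumarin C3=C4 bond rests on the preference of ketenes for electron-rich pi bonds, and holding the first stage at 80 °C keeps 5 below the temperature at which ethyl ynol ethers lose ethylene. Since the C8(C)–C8(B) bond is already present in 5 as an open sp2–sp bond, no cross-coupling at a position with four ortho substituents is called for.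

Step 7
Reactants: 13 8-(2-ethoxy-6-hydroxyphenyl)-7-methoxycoumarin
Product: 15 4-ethoxy-2-hydroxy-3-(7-methoxy-2-oxo-2H-chromen-8-yl)benzaldehyde, via hydroxymethylphenol 14 (not isolated)
Conditions: MgCl2 (anhydrous), Et3N, (CH2O)n, MeCN, reflux; then 1 M HCl
Reagents that add atoms: paraformaldehyde (as formaldehyde), C=O
Why: Casnati–Skattebøl ortho-formylation, in which magnesium-bound phenoxide delivers formaldehyde only to the single free ortho carbon (future C4a, para to OEt) to give 14, which a second formaldehyde oxidises to the aldehyde by hydride transfer.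

Step 8
Reactants: 1 umbelliferone; 16 ethyl bromoacetate
Product: 17 ethyl 2-[(2-oxo-2H-chromen-7-yl)oxy]acetate
Conditions: K2CO3, acetone, reflux
Reagents that add atoms: none
Why: Williamson ether synthesis of the phenoxide with a highly reactive alpha-bromo ester.

Step 9
Reactants: 17 ethyl 2-[(2-oxo-2H-chromen-7-yl)oxy]acetate
Product: 19 2-[(2-oxo-2H-chromen-7-yl)oxy]acetic acid, via lithium carboxylate 18 (not isolated)
Conditions: LiOH (1.2 equiv), THF/H2O, 0 °C to rt; then 1 M HCl
Reagents that add atoms: lithium hydroxide, [Li+].[OH-]
Why: Saponification of the oxygen-activated ethyl ester, which should outrun opening of the coumarin lactone, and any lactone that does open recloses spontaneously on acidification.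

Step 10
Reactants: 15 4-ethoxy-2-hydroxy-3-(7-methoxy-2-oxo-2H-chromen-8-yl)benzaldehyde; 19 2-[(2-oxo-2H-chromen-7-yl)oxy]acetic acid
Product: 21 7-ethoxy-8-(7-methoxy-2-oxo-2H-chromen-8-yl)-3-[(2-oxo-2H-chromen-7-yl)oxy]-2H-chromen-2-one, via mixed anhydride 20 (not isolated)
Conditions: Ac2O, Et3N, 120 °C
Reagents that add atoms: none
Why: Perkin–Oglialoro condensation, in which mixed anhydride 20 is enolised at its aryloxy-activated CH2 and adds to the aldehyde of 15, after which dehydration and lactonisation onto the neighbouring phenol close the pyranone of unit B, as established for 3-aryloxycoumarins from salicylaldehydes and aryloxyacetic acids.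

Step 11
Reactants: 21 7-ethoxy-8-(7-methoxy-2-oxo-2H-chromen-8-yl)-3-[(2-oxo-2H-chromen-7-yl)oxy]-2H-chromen-2-one
Product: 23 triumbelletin (7-hydroxy-8-(7-hydroxy-2-oxo-2H-chromen-8-yl)-3-[(2-oxo-2H-chromen-7-yl)oxy]-2H-chromen-2-one), via bis(dibromoborate) 22 (not isolated)
Conditions: BBr3 (excess), CH2Cl2, −78 °C to rt; then ice-water
Reagents that add atoms: none
Why: Lewis-acid cleavage of aryl alkyl ethers, in which bromide attacks the methyl and ethyl carbons of the boron-complexed ethers by SN2 to give 22 (hydrolysed on quench), while the C3–O–C7 ether joins two sp2 carbons and the three lactones only bind BBr3 reversibly, hence the excess.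

**Compound list**
1 | umbelliferone (7-hydroxycoumarin) | O=c1ccc2ccc(O)cc2o1 | starting material
2 | 7-hydroxy-8-iodocoumarin | O=c1ccc2ccc(O)c(I)c2o1 | intermediate
3 | 8-iodo-7-methoxycoumarin | COc1ccc2ccc(=O)oc2c1I | intermediate
4 | ethoxyacetylene | CCOC#C | starting material
5 | 8-(ethoxyethynyl)-7-methoxycoumarin | CCOC#Cc1c(OC)ccc2ccc(=O)oc12 | intermediate
6 | 3-oxocyclobutanecarboxylic acid | O=C1CC(C(=O)O)C1 | starting material
7 | 3-bromocyclobutanone | O=C1CC(Br)C1 | intermediate
8 | cyclobut-2-en-1-one | O=C1CC=C1 | intermediate
9 | vinylketene (buta-1,3-dien-1-one), not isolated | C=CC=C=O | intermediate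
10 | 3-ethoxy-2-(7-methoxy-2-oxo-2H-chromen-8-yl)-4-vinylcyclobut-2-en-1-one (racemic at C4), not isolated | C=CC1C(=O)C(c2c(OC)ccc3ccc(=O)oc23)=C1OCC | intermediate
11 | 3-ethoxy-2-(7-methoxy-2-oxo-2H-chromen-8-yl)hexa-1,3,5-trien-1-one, isomer with ketene and vinyl termini cis on the central C=C, not isolated | O=C=C(c1c(OC)ccc2ccc(=O)oc12)/C(OCC)=C\C=C | intermediate
12 | 3-ethoxy-2-(7-methoxy-2-oxo-2H-chromen-8-yl)cyclohexa-2,4-dien-1-one, not isolated | O=C1CC=CC(OCC)=C1c1c(OC)ccc2ccc(=O)oc12 | intermediate
13 | 8-(2-ethoxy-6-hydroxyphenyl)-7-methoxycoumarin (racemic axis) | CCOc1cccc(O)c1-c1c(OC)ccc2ccc(=O)oc12 | intermediate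
14 | 8-[6-ethoxy-2-hydroxy-3-(hydroxymethyl)phenyl]-7-methoxycoumarin (present as its magnesium salt), not isolated | CCOc1ccc(CO)c(O)c1-c1c(OC)ccc2ccc(=O)oc12 | intermediate
15 | 4-ethoxy-2-hydroxy-3-(7-methoxy-2-oxo-2H-chromen-8-yl)benzaldehyde | CCOc1ccc(C=O)c(O)c1-c1c(OC)ccc2ccc(=O)oc12 | intermediate
16 | ethyl bromoacetate | CCOC(=O)CBr | starting material
17 | ethyl 2-[(2-oxo-2H-chromen-7-yl)oxy]acetate | CCOC(=O)COc1ccc2ccc(=O)oc2c1 | intermediate
18 | lithium 2-[(2-oxo-2H-chromen-7-yl)oxy]acetate, not isolated | [Li+].[O-]C(=O)COc1ccc2ccc(=O)oc2c1 | intermediate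
19 | 2-[(2-oxo-2H-chromen-7-yl)oxy]acetic acid | O=C(O)COc1ccc2ccc(=O)oc2c1 | intermediate
20 | acetic 2-[(2-oxo-2H-chromen-7-yl)oxy]acetic anhydride, not isolated | CC(=O)OC(=O)COc1ccc2ccc(=O)oc2c1 | intermediate
21 | 7-ethoxy-8-(7-methoxy-2-oxo-2H-chromen-8-yl)-3-[(2-oxo-2H-chromen-7-yl)oxy]-2H-chromen-2-one | O=c1ccc2ccc(Oc3cc4ccc(OCC)c(-c5c(OC)ccc6ccc(=O)oc56)c4oc3=O)cc2o1 | intermediate
22 | bis(dibromoboryl) ether of triumbelletin, not isolated | O=c1ccc2ccc(Oc3cc4ccc(OB(Br)Br)c(-c5c(OB(Br)Br)ccc6ccc(=O)oc56)c4oc3=O)cc2o1 | intermediate
23 | triumbelletin | O=c1ccc2ccc(Oc3cc4ccc(O)c(-c5c(O)ccc6ccc(=O)oc56)c4oc3=O)cc2o1 | target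

**Step count**
Total: 11 steps.
Longest linear sequence: 7 steps from umbelliferone (steps 1, 2, 3, 6, 7, 10, 11).

**Steps most likely to fail**

Step 6.
- What may go wrong: self-condensation and polymerisation of cyclobutenone and vinylketene may outrun capture by the aryl-conjugated, only moderately nucleophilic ynol ether. Retro-ene loss of ethylene from 5 and acylation of the product phenol by surplus ketene may erode the material further.
- Fallback: it sets out from iodide 3 and makes the biaryl bond by a hindered Suzuki–Miyaura coupling. Commercial 3-ethoxyphenol is protected (MOMCl, i-Pr2NEt, CH2Cl2) as 1-ethoxy-3-(methoxymethoxy)benzene F1. This is lithiated between its two oxygens (n-BuLi, THF, 0 °C) and borylated (B(Oi-Pr)3, then aq NH4Cl) to [2-ethoxy-6-(methoxymethoxy)phenyl]boronic acid F2. Coupling of F2 with 3 (Pd(OAc)2, SPhos, K3PO4, toluene/H2O, 100 °C) should give 8-[2-ethoxy-6-(methoxymethoxy)phenyl]-7-methoxycoumarin F3. HCl in MeOH then removes the acetal, and the route is rejoined at 13.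

Step 3.
- What may go wrong: slow oxidative addition at the doubly ortho-substituted iodide may let copper-mediated oxidative homocoupling of the alkyne compete. Hydration of the ynol ether during work-up or chromatography may also compete.
- Fallback: it sets out from 4 and 3 and replaces the amine/copper protocol by a neutral Stille coupling of a preformed tin acetylide. Compound 4 is deprotonated (n-BuLi, THF, −78 °C) and quenched with Bu3SnCl to give tributyl(ethoxyethynyl)stannane F4. This is coupled with 3 (PdCl2(PPh3)2, DMF, 50 °C), and the route is rejoined at 5.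

Step 10.
- What may go wrong: O-acetylation of the hindered, hydrogen-bonded phenol may intervene before the C–C bond forms. So may thermal breakdown of the mixed anhydride through ketene oligomerisation.
- Fallback: it sets out from 19 and 15 and splits the condensation into two discrete operations without acetic anhydride. Acid 19 is converted (SOCl2, cat. DMF, CH2Cl2, reflux) into 2-[(2-oxo-2H-chromen-7-yl)oxy]acetyl chloride F5. This acylates 15 (Et3N, DMAP, CH2Cl2, 0 °C) to give 3-ethoxy-6-formyl-2-(7-methoxy-2-oxo-2H-chromen-8-yl)phenyl 2-[(2-oxo-2H-chromen-7-yl)oxy]acetate F6. An intramolecular aldol condensation (DBU, MeCN, rt to 50 °C) then closes the pyranone, and the route is rejoined at 21.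

**Further compounds**
F1 | step 6 | 1-ethoxy-3-(methoxymethoxy)benzene | CCOc1cccc(OCOC)c1
F2 | step 6 | [2-ethoxy-6-(methoxymethoxy)phenyl]boronic acid | CCOc1cccc(OCOC)c1B(O)O
F3 | step 6 | 8-[2-ethoxy-6-(methoxymethoxy)phenyl]-7-methoxycoumarin | CCOc1cccc(OCOC)c1-c1c(OC)ccc2ccc(=O)oc12
F4 | step 3 | tributyl(ethoxyethynyl)stannane | CCOC#C[Sn](CCCC)(CCCC)CCCC
F5 | step 10 | 2-[(2-oxo-2H-chromen-7-yl)oxy]acetyl chloride | O=C(Cl)COc1ccc2ccc(=O)oc2c1
F6 | step 10 | 3-ethoxy-6-formyl-2-(7-methoxy-2-oxo-2H-chromen-8-yl)phenyl 2-[(2-oxo-2H-chromen-7-yl)oxy]acetate | CCOc1ccc(C=O)c(OC(=O)COc2ccc3ccc(=O)oc3c2)c1-c1c(OC)ccc2ccc(=O)oc12
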